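The constant to read first is one the runs already hold, because a reading of J is of free J while a reading of G counts all its forms, free or not.

the same everywhere: J 0.010 M
- blue: X 0.95 equiv; E 2 equiv; temperature 20 °C; run made earlier
- ochre: X 0.95 equiv; E 1.3 equiv; temperature 35 °C; run made earlier
- red: X 0.95 equiv; E 3 equiv; temperature 20 °C; run made earlier
- epsilon: X 0.950 equiv (fed, over 5.0 h); E 2.00 equiv; temperature 35 °C; all else is in the flask from the start; the feed brings no volume worth counting; time 6.0 h
- zeta: X 0.950 equiv; E 2.00 equiv; everything together at the start at −5 °C, warmed to 35 °C at 5.0 h; time 6.0 h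
- delta: X 0.950 equiv; E 2.00 equiv; temperature 35 °C; everything together at the start; time 6.0 h
- theta: X 0.950 equiv; E 2.00 equiv (in portions, 5, over 5.0 h); temperature 35 °C; first portion at the start, last at 5.0 h; time 6.0 h
- eta: X 0.950 equiv (fed, over 5.0 h); E 2.00 equiv; the addition at −5 °C, then warmed to 35 °C; the feed brings no volume worth counting; time 6.0 h

| run | time / h | G / % | J / % |
|---|---|---|---|
| blue | 2.00 | 36 | 37 |
| blue | 3.00 | 40 | 24 |
| blue | 5.00 | 50 | 20 |
| blue | 6.00 | 55 | 21 |
| blue | 8.00 | 54 | 17 |
| blue | 10.0 | 57 | 14 |
| blue | 12.0 | 53 | 14 |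
| ochre | 0.250 | 20 | 69 |
| ochre | 0.667 | 37 | 45 |
| ochre | 1.33 | 45 | 33 |
| ochre | 2.00 | 52 | 29 |
| ochre | 3.00 | 55 | 25 |
| ochre | 4.00 | 50 | 24 |
| ochre | 5.00 | 54 | 22 |
| red | 1.33 | 29 | 47 |
| red | 3.00 | 43 | 28 |
| red | 4.00 | 47 | 23 |
| red | 6.00 | 46 | 23 |
| red | 8.00 | 50 | 16 |
| red | 10.0 | 49 | 21 |

(standard deviation of a reading: 2 percentage points)

- what was read earlier has a scatter of 2 percentage points, one standard deviation
- a reading or a percentage of G counts all its forms, free or not
- a reading of J is of its free form alone

- the best flask by amount of G, in percent of the J charged; "all alike" if 1.5 percentage points covers them all (epsilon / zeta / delta / theta / eta / all alike)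
- amount of G at the end, in percent of the J charged, epsilon
- amount of G at the end, in percent of the J charged, zeta
- amount of G at the end, in percent of the J charged, delta
- amount of G at the end, in percent of the J charged, theta
- amount of G at the end, in percent of the J charged, eta

The decision for the next run is whether E goes in at once or in portions. In the ochre run, J and G together fall short of the charge. I take the gap b as J held to G in a fast association, with each pair counted once as G. From 3.00 h on, the ochre readings average 23.7% J and 53.0% G, so:

b = 1 − J − G = 23.3%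

Your carried quantity is the binding number κ, the association constant times the J charged, read here at 35 °C and 0.010 M, with every amount a fraction of the J charged:

κ = b / (J (G − b)) = 3.32

For any G in hand at those settings, solve b = κ(1 − G − b)(G − b); free J is then 1 − G − b.

For the split of X between J and E, the number I watch is E over free J. At this late free J, with E at its full charge of 2.00 equiv, the ratio is 8.45. With a first portion of 0.400 in its place, the same free J gives 1.69, which is smaller. So I would charge theta, with E in portions at 35 °C.

The forecast also names theta, with theta at 55%, delta at 52%, epsilon at 52.5%, and zeta and eta at 45% and 45%, on the ground that “Dosing E keeps its level low”.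

Theta gives 62.2% of G, more than any other flask, while delta gives 50.2%, epsilon 48.2%, zeta 47.3% and eta 44.0%.

    J + X → G (k = 2.14 M⁻¹ min⁻¹, Ea = 43.0 kJ mol⁻¹)
    E + X → L (k = 0.469 M⁻¹ min⁻¹, Ea = 75.0 kJ mol⁻¹)
    J + G ⇌ D, settled at all times (K = 290 M⁻¹, ΔH = −48.0 kJ mol⁻¹)
    X ⇌ Q (K = 1.90, k = 0.00120 min⁻¹, Ea = 107 kJ mol⁻¹, ΔH = −63.0 kJ mol⁻¹)
    2 X → Z (k = 0.0701 M⁻¹ min⁻¹, Ea = 61.0 kJ mol⁻¹)
    (constants at 35 °C)

At 6.00 h, theta holds L at 0.00201 M against 0.00375 M in delta. D is the pair that b counted. Put theta's G into the equation with κ and you get b of 21.7% and free J of 16.1%; the flask holds 17.1%.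

Now take a flask like eta but with 0.240 equiv of X. At its G of 14.5%, κ gives b of 10.3% and free J of 75.2%. The computed J at 6.00 h is 75.6%.

All runs come from a simulation on assumed constants.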